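## Retrosynthetic overview

1. Numbering: carbocycle C1 (CH–iPr), C2 (CH–O), C3=C4, C5, C6 (C=O), C7, C8 (CH–CH3), C9, C10=C11 (E), C12 (C(OH)CH3), C13, C14 (CH–OAc); the lactone carbonyl (C15) sits on C4 and the ring oxygen on C2.
2. Feature used: the butenolide C2–C3=C4–C15(=O)–O bridges C2 and C4 of the 14-membered ring and is the sum of an aldehyde (C2), a terminal alkyne (C3≡C4) and CO. One titanium-mediated [2+2+1] step forms C2–C3, C4–C15 and C15–O, so butenolide and carbocycle close together; no ring of the target exists before it.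
3. The open-chain ynal comes from an Evans syn-aldol (C1–C14 bond; sets C1 and C14), a Sharpless epoxidation/hydride opening of a dienol (C12), a vinylogous HWE olefination (C10=C11) and propargylation/oxidation/ketalisation at C6. C8 comes from methyl hydrogen (R)-3-methylglutarate.
4. After ring closure: desilylation, acetylation of the secondary C14 hydroxyl, ketal hydrolysis.

Key step: step 18

Remarks on the chemistry:
- "Bicyclic butenolide" below means the target skeleton: 1-isopropyl-8,12-dimethylcyclotetradeca-3,10-diene (C1–C14) bridged by the lactone C2–O–C15(=O)–C4.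
- Where a CIP descriptor changes between compounds without a reaction at that centre (C1, C8), only the priorities change.
- Assumption: the commercial phosphonate is an E/Z mixture; any 2Z-dienoate from step 8 would be removed by chromatography (at the ester or the dienol) before the epoxidation. Minor diastereomers from imperfect enantiopurity of the two chiral inputs would be removed after step 14.

## Route

Step 1
Reactants: 1 (R)-4-benzyl-1,3-oxazolidin-2-one; 2 3-methylbutanoyl chloride (isovaleryl chloride)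
Product: 4 (R)-4-benzyl-3-(3-methylbutanoyl)-1,3-oxazolidin-2-one, via N-lithio oxazolidinone 3 (not isolated)
Conditions: n-BuLi, THF, −78 °C; then 2, −78 → 0 °C
Reagents that add atoms: none
Why: N-acylation of the lithiated oxazolidinone by the acid chloride (standard preparation of an Evans imide), which touches no stereocentre.

Step 2
Reactants: 5 methyl hydrogen (R)-3-methylglutarate
Product: 6 methyl (R)-5-hydroxy-3-methylpentanoate
Conditions: BH3·SMe2, THF, −10 °C → rt; MeOH quench
Reagents that add atoms: none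
Why: Chemoselective borane reduction (via the acyloxyborane) reduces the carboxylic acid (C6) far faster than the ester and leaves C8 untouched; the hydroxy ester is used at once so that it does not lactonise.

Step 3
Reactants: 6 methyl (R)-5-hydroxy-3-methylpentanoate
Product: 7 methyl (R)-3-methyl-5-oxopentanoate
Conditions: TEMPO (cat.), PhI(OAc)2, CH2Cl2, rt
Reagents that add atoms: none
Why: Oxoammonium (TEMPO) oxidation of the primary alcohol stops at the aldehyde under neutral conditions that neither enolise nor lactonise the substrate.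

Step 4
Reactants: 7 methyl (R)-3-methyl-5-oxopentanoate; 8 propargyl bromide
Product: 10 methyl (3R)-5-hydroxy-3-methyloct-7-ynoate (both C5 epimers), via allenylzinc bromide 9 (not isolated)
Conditions: Zn dust, 8, THF, 0 °C; then 7, −78 → 0 °C; aq. NH4Cl
Reagents that add atoms: none
Why: Barbier-type propargylation in which allenylzinc bromide adds through its γ-carbon (SE2′) to give the homopropargylic alcohol and leaves the ester alone; the new carbinol centre (C6 of the target) is formed without control and is removed by oxidation in step 5.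

Step 5
Reactants: 10 methyl (3R)-5-hydroxy-3-methyloct-7-ynoate
Product: 11 methyl (R)-3-methyl-5-oxooct-7-ynoate
Conditions: Dess–Martin periodinane, NaHCO3, CH2Cl2, 0 °C → rt
Reagents that add atoms: none
Why: Dess–Martin oxidation is non-basic, so the β,γ-alkynyl ketone should form without isomerising to the allenyl ketone; it is carried forward crude.

Step 6
Reactants: 11 methyl (R)-3-methyl-5-oxooct-7-ynoate
Product: 12 methyl (R)-3-methyl-4-[2-(prop-2-yn-1-yl)-1,3-dioxolan-2-yl]butanoate
Conditions: (Me3SiOCH2)2, TMSOTf (cat.), CH2Cl2, −78 → −20 °C; pyridine quench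
Reagents that add atoms: 1,2-bis(trimethylsilyloxy)ethane, C[Si](C)(C)OCCO[Si](C)(C)C
Why: Noyori ketalisation (aprotic, low temperature) is the method that protects β,γ-unsaturated ketones without moving the unsaturation, and it locks C6 so that the C5 methylene can no longer enolise toward an allene.

Step 7
Reactants: 12 methyl (R)-3-methyl-4-[2-(prop-2-yn-1-yl)-1,3-dioxolan-2-yl]butanoate
Product: 13 (S)-3-methyl-4-[2-(prop-2-yn-1-yl)-1,3-dioxolan-2-yl]butanal
Conditions: i-Bu2AlH, CH2Cl2, −78 °C; MeOH, aq. KNaC4H4O6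
Reagents that add atoms: none
Why: Partial reduction of the methyl ester at −78 °C stops at the aluminium hemiacetal, which releases the C10 aldehyde on work-up.

Step 8
Reactants: 13 (S)-3-methyl-4-[2-(prop-2-yn-1-yl)-1,3-dioxolan-2-yl]butanal; 14 triethyl 3-methyl-4-phosphonocrotonate
Product: 16 ethyl (2E,4E,7S)-3,7-dimethyl-8-[2-(prop-2-yn-1-yl)-1,3-dioxolan-2-yl]octa-2,4-dienoate, via lithiated phosphonate 15 (not isolated)
Conditions: 14, LiN(SiMe3)2, THF, −78 °C; then 13, −78 → 0 °C
Reagents that add atoms: none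
Why: Vinylogous Horner–Wadsworth–Emmons olefination in which the stabilised anion gives the new C10=C11 bond as E and the C12=C13 bond, which equilibrates in the delocalised anion, mainly as E.

Step 9
Reactants: 16 ethyl (2E,4E,7S)-3,7-dimethyl-8-[2-(prop-2-yn-1-yl)-1,3-dioxolan-2-yl]octa-2,4-dienoate
Product: 17 (2E,4E,7S)-3,7-dimethyl-8-[2-(prop-2-yn-1-yl)-1,3-dioxolan-2-yl]octa-2,4-dien-1-ol
Conditions: i-Bu2AlH (2.5 equiv), CH2Cl2, −78 °C; aq. KNaC4H4O6
Reagents that add atoms: none
Why: 1,2-Reduction of the conjugated ester by the aluminium hydride gives the allylic alcohol (C14–OH) without touching the diene, ketal or alkyne.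

Step 10
Reactants: 17 (2E,4E,7S)-3,7-dimethyl-8-[2-(prop-2-yn-1-yl)-1,3-dioxolan-2-yl]octa-2,4-dien-1-ol
Product: 18 [(2R,3R)-3-methyl-3-[(1E,4S)-4-methyl-5-[2-(prop-2-yn-1-yl)-1,3-dioxolan-2-yl]pent-1-en-1-yl]oxiran-2-yl]methanol
Conditions: Ti(OiPr)4 (10 mol%), D-(−)-diisopropyl tartrate (12 mol%), t-BuOOH, 4 Å MS, CH2Cl2, −25 °C; NaOH/brine work-up
Reagents that add atoms: tert-butyl hydroperoxide, CC(C)(C)OO
Why: Katsuki–Sharpless asymmetric epoxidation oxidises only the allylic C12=C13 alkene, and D-(−)-tartrate delivers oxygen to the face that gives the (2R,3R)-epoxide from this 2E-3-methyl allylic alcohol (L-(+)-tartrate gives the 2S,3S series), which fixes C12; catalytic loading, sieves and a basic work-up are chosen because the tertiary allylic epoxide is acid-labile.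

Step 11
Reactants: 18 epoxy alcohol
Product: 19 (3S,4E,7S)-3,7-dimethyl-8-[2-(prop-2-yn-1-yl)-1,3-dioxolan-2-yl]oct-4-ene-1,3-diol
Conditions: NaAlH2(OCH2CH2OMe)2, THF, −20 → 0 °C; aq. KNaC4H4O6
Reagents that add atoms: none
Why: Regioselective hydride opening of a 2,3-epoxy alcohol, in which the C14 alkoxyaluminate delivers hydride internally to C13 and gives the 1,3-diol while the C12–O bond, and so the C12 configuration (now S by CIP), stays intact.

Step 12
Reactants: 19 (3S,4E,7S)-diol
Product: 20 (3S,4E,7S)-3,7-dimethyl-8-[2-(prop-2-yn-1-yl)-1,3-dioxolan-2-yl]-1,3-bis(triethylsilyloxy)oct-4-ene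
Conditions: TESOTf (2.5 equiv), 2,6-lutidine, CH2Cl2, −78 → 0 °C
Reagents that add atoms: triethylsilyl trifluoromethanesulfonate, CC[Si](CC)(CC)OS(=O)(=O)C(F)(F)F
Why: Silyl triflate with 2,6-lutidine silylates both the primary and the hindered tertiary allylic hydroxyl, and a ketone ketal is known to survive these conditions.

Step 13
Reactants: 20 bis(triethylsilyl) ether
Product: 21 (3S,4E,7S)-3,7-dimethyl-8-[2-(prop-2-yn-1-yl)-1,3-dioxolan-2-yl]-3-(triethylsilyloxy)oct-4-enal
Conditions: (COCl)2, DMSO, CH2Cl2, −78 → −40 °C; Et3N, −78 → 0 °C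
Reagents that add atoms: none
Why: Swern conditions convert a primary triethylsilyl ether directly into the aldehyde (the chlorosulfonium salt cleaves the unhindered Si–O bond) while the tertiary silyl ether stays, so C14 is oxidised without a separate deprotection.

Step 14
Reactants: 4 (R)-4-benzyl-3-(3-methylbutanoyl)-1,3-oxazolidin-2-one; 21 aldehyde
Product: 23 (R)-4-benzyl-3-[(2R,3S,5S,6E,9S)-3-hydroxy-5,9-dimethyl-2-(propan-2-yl)-10-[2-(prop-2-yn-1-yl)-1,3-dioxolan-2-yl]-5-(triethylsilyloxy)dec-6-enoyl]-1,3-oxazolidin-2-one, via dibutylboron Z-enolate 22 (not isolated)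
Conditions: 4, n-Bu2BOTf, i-Pr2NEt, CH2Cl2, 0 °C; then 21, −78 → 0 °C; pH 7 buffer, MeOH, H2O2, 0 °C
Reagents that add atoms: none
Why: Evans syn-aldol, in which the Z-boron enolate reacts through a Zimmerman–Traxler chair with one enolate face shielded by the (R)-benzyl auxiliary, sets C1 (R) and C14 (S) syn to each other under reagent control that should override the remote C12 centre.

Step 15
Reactants: 23 aldol adduct
Product: 24 (R)-4-benzyl-3-[(2R,3S,5S,6E,9S)-5,9-dimethyl-2-(propan-2-yl)-10-[2-(prop-2-yn-1-yl)-1,3-dioxolan-2-yl]-3,5-bis(triethylsilyloxy)dec-6-enoyl]-1,3-oxazolidin-2-one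
Conditions: TESOTf, 2,6-lutidine, CH2Cl2, −78 → 0 °C
Reagents that add atoms: triethylsilyl trifluoromethanesulfonate, CC[Si](CC)(CC)OS(=O)(=O)C(F)(F)F
Why: Standard silylation of the secondary aldol hydroxyl, which blocks retro-aldol and ensures that no O–H group meets the titanium reagent later.

Step 16
Reactants: 24 silylated imide
Product: 25 (2S,3S,5S,6E,9S)-5,9-dimethyl-2-(propan-2-yl)-10-[2-(prop-2-yn-1-yl)-1,3-dioxolan-2-yl]-3,5-bis(triethylsilyloxy)dec-6-en-1-ol
Conditions: LiBH4, MeOH (1 equiv), THF, 0 °C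
Reagents that add atoms: none
Why: Reductive cleavage of the imide (borohydride attacks the exocyclic carbonyl) gives the primary C2 alcohol and returns the auxiliary without epimerising C1.

Step 17
Reactants: 25 primary alcohol
Product: 26 (2R,3S,5S,6E,9S)-5,9-dimethyl-2-(propan-2-yl)-10-[2-(prop-2-yn-1-yl)-1,3-dioxolan-2-yl]-3,5-bis(triethylsilyloxy)dec-6-enal
Conditions: Dess–Martin periodinane, NaHCO3, CH2Cl2, 0 °C → rt
Reagents that add atoms: none
Why: Buffered Dess–Martin oxidation gives the α-branched C2 aldehyde without epimerising C1 or eliminating the β-silyloxy group; the aldehyde is used at once.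

Step 18
Reactants: 26 open-chain ynal; 27 carbon monoxide
Product: 30 6,6-ethylenedioxy-12,14-bis(triethylsilyloxy) bicyclic butenolide (1S,2R,8S,10E,12S,14S), via oxatitanacyclopentene 28 (not isolated), via acyl titanium complex 29 (not isolated)
Conditions: Cp2Ti(PMe3)2 (1.3 equiv), toluene, about 2 mM, slow addition of 26, −20 °C → rt; then CO (1 atm), rt → 60 °C
Reagents that add atoms: none
Why: Proposed new method: divalent titanium (Cp2Ti(PMe3)2) takes up the C2 aldehyde as an η2 complex and the tethered 1-alkyne inserts with its unsubstituted carbon C3 bonding to C2 to give oxatitanacyclopentene 28 (tetravalent titanium), CO then inserts into the Ti–C4 bond to give acyl complex 29, and reductive elimination of acyl and alkoxide forms the lactone C15–O bond and leaves Cp2Ti(CO)2. The closest known reaction type is the intramolecular hetero-Pauson–Khand cyclocarbonylation of short-tethered alkynyl aldehydes and ketones to fused butenolides (with Cp2Ti(PMe3)2, Mo(CO)6 or Ru3(CO)12), and the ring-size precedent for the metallacycle-forming event is the nickel-catalysed reductive macrocyclisation of terminal ynals, which closes 14-membered rings by C–C bond formation at the terminal alkyne carbon through the analogous oxametallacyclopentene. The butenolide closes as a [2+2+1] annulation of C2=O, C3≡C4 and CO, and the 14-membered carbocycle closes end to end through the same C2–C3 bond, endo with respect to the alkyne, the syn addition across C3≡C4 placing C2 and C5 trans so that C3=C4 is the E-alkene of the large ring. The one new stereocentre, C2, is set when the alkyne attacks the coordinated aldehyde: Felkin-type 1,2-induction from C1 (C14 chain anti to the incoming carbon, attack past H) would place the C2 oxygen syn to the isopropyl group as required, but this is not assured because the macrocyclic transition state may override it. The step needs ring closure to win over pinacol-type and alkyne–aldehyde oligomerisation (slow addition to a slight excess of the titanium reagent at high dilution), C–C bond formation at C3 and not C4 (secured by sterics, since C4 carries the C5 chain) and an otherwise inert substrate (secured by the C6 ketal and the two silyl ethers, which leave aldehyde and alkyne as the only groups able to form a metallacycle). The acidic C3–H of the 1-alkyne is the recognised weak point of low-valent titanocene chemistry, which is why the reagent is used in stoichiometric amount and the complexation stage is run cold before CO is admitted.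

Step 19
Reactants: 30 protected bicyclic butenolide
Product: 31 6,6-ethylenedioxy-12,14-dihydroxy bicyclic butenolide (1R,2R,8S,10E,12S,14S)
Conditions: HF·pyridine, pyridine, THF, 0 °C → rt
Reagents that add atoms: none
Why: Buffered fluoride cleavage of both triethylsilyl ethers spares the ketal and avoids the basic conditions that could deprotonate the butenolide γ-position (C2).

Step 20
Reactants: 31 diol
Product: 32 14-acetoxy-6,6-ethylenedioxy-12-hydroxy bicyclic butenolide (1R,2R,8S,10E,12S,14S)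
Conditions: Ac2O (1.2 equiv), pyridine, DMAP (cat.), CH2Cl2, 0 °C
Reagents that add atoms: acetic anhydride, CC(=O)OC(C)=O
Why: DMAP-catalysed acylation is far faster at the secondary C14 hydroxyl than at the tertiary C12 hydroxyl, and the ketone is still masked so that C5 cannot enolise in base.

Step 21
Reactants: 32 acetate ketal
Product: 33 CNP0200490.2, 14-acetoxy-12-hydroxy-6-oxo bicyclic butenolide (1R,2R,8S,10E,12S,14S)
Conditions: PPTS, acetone/H2O (9:1), 45 °C
Reagents that add atoms: water, O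
Why: Mild acid-catalysed ketal hydrolysis (transketalisation to acetone) frees the C6 ketone under conditions that should leave the acetate, the tertiary allylic alcohol and the C5 methylene undisturbed.

## Compound list

1 | (R)-4-benzyl-1,3-oxazolidin-2-one | O=C1N[C@H](Cc2ccccc2)CO1 | starting material
2 | 3-methylbutanoyl chloride (isovaleryl chloride) | CC(C)CC(Cl)=O | starting material
3 | N-lithio derivative of 1 | [Li]N1[C@H](Cc2ccccc2)COC1=O | intermediate (not isolated)
4 | (R)-4-benzyl-3-(3-methylbutanoyl)-1,3-oxazolidin-2-one | CC(C)CC(=O)N1[C@H](Cc2ccccc2)COC1=O | intermediate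
5 | methyl hydrogen (R)-3-methylglutarate | COC(=O)C[C@H](C)CC(=O)O | starting material
6 | methyl (R)-5-hydroxy-3-methylpentanoate | COC(=O)C[C@H](C)CCO | intermediate
7 | methyl (R)-3-methyl-5-oxopentanoate | COC(=O)C[C@H](C)CC=O | intermediate
8 | propargyl bromide (3-bromoprop-1-yne) | C#CCBr | starting material
9 | allenylzinc bromide | C=C=C[Zn]Br | intermediate (not isolated)
10 | methyl (3R)-5-hydroxy-3-methyloct-7-ynoate (both C5 epimers) | COC(=O)C[C@H](C)CC(O)CC#C | intermediate
11 | methyl (R)-3-methyl-5-oxooct-7-ynoate | COC(=O)C[C@H](C)CC(=O)CC#C | intermediate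
12 | methyl (R)-3-methyl-4-[2-(prop-2-yn-1-yl)-1,3-dioxolan-2-yl]butanoate | COC(=O)C[C@H](C)CC1(CC#C)OCCO1 | intermediate
13 | (S)-3-methyl-4-[2-(prop-2-yn-1-yl)-1,3-dioxolan-2-yl]butanal | O=CC[C@H](C)CC1(CC#C)OCCO1 | intermediate
14 | triethyl 3-methyl-4-phosphonocrotonate (ethyl 4-(diethoxyphosphoryl)-3-methylbut-2-enoate, E/Z mixture) | CCOC(=O)C=C(C)CP(=O)(OCC)OCC | starting material
15 | lithium salt of the γ-carbanion of 14 | [Li+].CCOC(=O)C=C(C)[CH-]P(=O)(OCC)OCC | intermediate (not isolated)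
16 | ethyl (2E,4E,7S)-3,7-dimethyl-8-[2-(prop-2-yn-1-yl)-1,3-dioxolan-2-yl]octa-2,4-dienoate | CCOC(=O)/C=C(C)/C=C/C[C@H](C)CC1(CC#C)OCCO1 | intermediate
17 | (2E,4E,7S)-3,7-dimethyl-8-[2-(prop-2-yn-1-yl)-1,3-dioxolan-2-yl]octa-2,4-dien-1-ol | OC/C=C(C)/C=C/C[C@H](C)CC1(CC#C)OCCO1 | intermediate
18 | [(2R,3R)-3-methyl-3-[(1E,4S)-4-methyl-5-[2-(prop-2-yn-1-yl)-1,3-dioxolan-2-yl]pent-1-en-1-yl]oxiran-2-yl]methanol | OC[C@H]1O[C@]1(C)/C=C/C[C@H](C)CC2(CC#C)OCCO2 | intermediate
19 | (3S,4E,7S)-3,7-dimethyl-8-[2-(prop-2-yn-1-yl)-1,3-dioxolan-2-yl]oct-4-ene-1,3-diol | OCC[C@](C)(O)/C=C/C[C@H](C)CC1(CC#C)OCCO1 | intermediate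
20 | (3S,4E,7S)-3,7-dimethyl-8-[2-(prop-2-yn-1-yl)-1,3-dioxolan-2-yl]-1,3-bis(triethylsilyloxy)oct-4-ene | CC[Si](CC)(CC)OCC[C@](C)(O[Si](CC)(CC)CC)/C=C/C[C@H](C)CC1(CC#C)OCCO1 | intermediate
21 | (3S,4E,7S)-3,7-dimethyl-8-[2-(prop-2-yn-1-yl)-1,3-dioxolan-2-yl]-3-(triethylsilyloxy)oct-4-enal | O=CC[C@](C)(O[Si](CC)(CC)CC)/C=C/C[C@H](C)CC1(CC#C)OCCO1 | intermediate
22 | dibutylboron (Z)-enolate of 4 | CC(C)/C=C(\OB(CCCC)CCCC)N1[C@H](Cc2ccccc2)COC1=O | intermediate (not isolated)
23 | (R)-4-benzyl-3-[(2R,3S,5S,6E,9S)-3-hydroxy-5,9-dimethyl-2-(propan-2-yl)-10-[2-(prop-2-yn-1-yl)-1,3-dioxolan-2-yl]-5-(triethylsilyloxy)dec-6-enoyl]-1,3-oxazolidin-2-one | O[C@@H](C[C@](C)(O[Si](CC)(CC)CC)/C=C/C[C@H](C)CC1(CC#C)OCCO1)[C@H](C(=O)N2[C@H](Cc3ccccc3)COC2=O)C(C)C | intermediate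
24 | (R)-4-benzyl-3-[(2R,3S,5S,6E,9S)-5,9-dimethyl-2-(propan-2-yl)-10-[2-(prop-2-yn-1-yl)-1,3-dioxolan-2-yl]-3,5-bis(triethylsilyloxy)dec-6-enoyl]-1,3-oxazolidin-2-one | CC[Si](CC)(CC)O[C@@H](C[C@](C)(O[Si](CC)(CC)CC)/C=C/C[C@H](C)CC1(CC#C)OCCO1)[C@H](C(=O)N2[C@H](Cc3ccccc3)COC2=O)C(C)C | intermediate
25 | (2S,3S,5S,6E,9S)-5,9-dimethyl-2-(propan-2-yl)-10-[2-(prop-2-yn-1-yl)-1,3-dioxolan-2-yl]-3,5-bis(triethylsilyloxy)dec-6-en-1-ol | CC[Si](CC)(CC)O[C@@H](C[C@](C)(O[Si](CC)(CC)CC)/C=C/C[C@H](C)CC1(CC#C)OCCO1)[C@H](CO)C(C)C | intermediate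
26 | (2R,3S,5S,6E,9S)-5,9-dimethyl-2-(propan-2-yl)-10-[2-(prop-2-yn-1-yl)-1,3-dioxolan-2-yl]-3,5-bis(triethylsilyloxy)dec-6-enal (C3-alkyne C2-aldehyde; C6 dioxolane; C12 and C14 triethylsilyl ethers) | CC[Si](CC)(CC)O[C@@H](C[C@](C)(O[Si](CC)(CC)CC)/C=C/C[C@H](C)CC1(OCCO1)CC#C)[C@H](C=O)C(C)C | intermediate
27 | carbon monoxide | [C-]#[O+] | starting material
28 | oxatitanacyclopentene: Cp2Ti bonded to C4 and to the C2 oxygen, 14-membered ring closed through C2–C3 (1R,2S,8S,10E,12S,14S; C6 dioxolane; 12,14-bis(triethylsilyloxy)) | CC[Si](CC)(CC)O[C@H]1C[C@](C)(O[Si](CC)(CC)CC)/C=C/C[C@H](C)CC3(OCCO3)CC2=C[C@@H](O[Ti]2(C4C=CC=C4)C5C=CC=C5)[C@@H]1C(C)C | intermediate (not isolated)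
29 | acyl titanium complex: CO inserted between Ti and C4 (six-membered Ti–O–C2–C3=C4–C15(=O) ring; same spatial arrangement as 28) | CC[Si](CC)(CC)O[C@H]1C[C@](C)(O[Si](CC)(CC)CC)/C=C/C[C@H](C)CC3(OCCO3)CC2=C[C@@H](O[Ti](C4C=CC=C4)(C5C=CC=C5)C2=O)[C@@H]1C(C)C | intermediate (not isolated)
30 | 6,6-ethylenedioxy-12,14-bis(triethylsilyloxy) bicyclic butenolide (1S,2R,8S,10E,12S,14S; C1 is S only through the CIP effect of the silyl ether) | CC[Si](CC)(CC)O[C@H]1C[C@](C)(O[Si](CC)(CC)CC)/C=C/C[C@H](C)CC3(OCCO3)CC2=C[C@@H](OC2=O)[C@@H]1C(C)C | intermediate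
31 | 6,6-ethylenedioxy-12,14-dihydroxy bicyclic butenolide (1R,2R,8S,10E,12S,14S) | O[C@H]1C[C@](C)(O)/C=C/C[C@H](C)CC3(OCCO3)CC2=C[C@@H](OC2=O)[C@@H]1C(C)C | intermediate
32 | 14-acetoxy-6,6-ethylenedioxy-12-hydroxy bicyclic butenolide (1R,2R,8S,10E,12S,14S) | CC(=O)O[C@H]1C[C@](C)(O)/C=C/C[C@H](C)CC3(OCCO3)CC2=C[C@@H](OC2=O)[C@@H]1C(C)C | intermediate
33 | CNP0200490.2: (5S,7E,9S,11S,12R,13R)-9-hydroxy-5,9-dimethyl-3,15-dioxo-12-(propan-2-yl)-14-oxabicyclo[11.2.1]hexadeca-1(16),7-dien-11-yl acetate (1R,2R,8S,10E,12S,14S in the numbering used here) | CC(=O)O[C@H]1C[C@](C)(O)/C=C/C[C@H](C)CC(=O)CC2=C[C@@H](OC2=O)[C@@H]1C(C)C | target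

## Step count and risks

Total: 21 steps. Longest linear sequence: 20 steps (5 → 33, steps 2–21); step 1 is a one-step side branch.

**1. Step 18 (key step; proposed new method).** Ring closure may lose to oligomerisation or pinacol-type coupling across a 14-atom tether, titanium may deprotonate the 1-alkyne, the acyl–alkoxide reductive elimination may stall, or the alkyne may add to the wrong aldehyde face. The fallback uses known chemistry and sets out from alcohol 25.
- The alkyne would be iodinated (N-iodosuccinimide, AgNO3 cat., acetone) to the iodoalkyne alcohol F1 and oxidised (Dess–Martin periodinane) to the iodoalkynal F2.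
- A Nozaki–Hiyama–Kishi macrocyclisation (CrCl2, NiCl2 cat., THF, high dilution) would form C2–C3 and the 14-membered ring as the cyclic propargylic alcohol F3; C2 epimers would be separated here.
- Hydroxyl-directed trans-hydroalumination (NaAlH2(OCH2CH2OMe)2, THF; then I2, −78 °C) would give the (Z)-4-iodo allylic alcohol F4.
- Carbonylative lactonisation (Pd(PPh3)4, CO, K2CO3, THF) would close the butenolide and come back to the route at 30.

**2. Step 6 (with step 5).** The β,γ-alkynyl ketone 11 may isomerise to the allenyl ketone, or cyclise to a furan, before the ketal is in place. The fallback sets out from aldehyde 7 and makes the alkyne last, from a carbonyl group, so that no propargyl ketone is ever present.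
- Zinc-mediated allylation (allyl bromide, Zn, THF/aq. NH4Cl) would give the homoallylic alcohol F5, and Dess–Martin oxidation the β,γ-enone F6.
- Noyori ketalisation would give the allyl dioxolane F7, and ozonolysis (O3, CH2Cl2, −78 °C; PPh3) the ketal aldehyde F8.
- Ohira–Bestmann homologation (dimethyl (1-diazo-2-oxopropyl)phosphonate, K2CO3, MeOH) would turn the aldehyde into the terminal alkyne and come back to the route at 12.

**3. Step 10 (and the opening in step 11).** The tertiary allylic epoxide may be opened by the Lewis-acidic titanium alkoxide medium as it forms, or hydride may open it in the SN2′ sense. The fallback sets out from aldehyde 13, takes C12 from the chiral pool and makes C10=C11 by Julia–Kocienski olefination.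
- Sulfone half: 13 would be reduced (NaBH4, MeOH) to the alcohol F9, converted by Mitsunobu reaction (1-phenyl-1H-tetrazole-5-thiol, PPh3, diisopropyl azodicarboxylate) into the sulfide F10 and oxidised (H2O2, (NH4)6Mo7O24, EtOH) to the sulfone F11.
- Aldehyde half: commercial (R)-2-methylglycidol would be protected (NaH, 4-methoxybenzyl chloride) as the ether F12 and opened at its CH2 terminus by 2-lithio-1,3-dithiane to the tertiary alcohol F13. Silylation (TESOTf, 2,6-lutidine) would give the silyl ether F14, removal of the 4-methoxybenzyl group (DDQ, pH 7 buffer) the primary alcohol F15, and Dess–Martin oxidation the aldehyde F16.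
- Olefination of F16 with the anion of F11 (KN(SiMe3)2, DME, −60 °C → rt) would give the E-alkene F17; dithiane hydrolysis (MeI, CaCO3, MeCN/H2O) would come back to the route at 21.

## Further compounds

F1 | step 18 | (2S,3S,5S,6E,9S)-10-[2-(3-iodoprop-2-yn-1-yl)-1,3-dioxolan-2-yl]-5,9-dimethyl-2-(propan-2-yl)-3,5-bis(triethylsilyloxy)dec-6-en-1-ol | CC[Si](CC)(CC)O[C@@H](C[C@](C)(O[Si](CC)(CC)CC)/C=C/C[C@H](C)CC1(CC#CI)OCCO1)[C@H](CO)C(C)C
F2 | step 18 | (2R,3S,5S,6E,9S)-10-[2-(3-iodoprop-2-yn-1-yl)-1,3-dioxolan-2-yl]-5,9-dimethyl-2-(propan-2-yl)-3,5-bis(triethylsilyloxy)dec-6-enal | CC[Si](CC)(CC)O[C@@H](C[C@](C)(O[Si](CC)(CC)CC)/C=C/C[C@H](C)CC1(CC#CI)OCCO1)[C@H](C=O)C(C)C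
F3 | step 18 | cyclic propargylic alcohol: 14-membered ring C1–C14 closed through C2–C3, C3≡C4 alkyne, 2-hydroxy, 6,6-ethylenedioxy, 12,14-bis(triethylsilyloxy), spatial arrangement at C1, C2, C8, C12, C14 as in 30 | CC[Si](CC)(CC)O[C@H]1C[C@](C)(O[Si](CC)(CC)CC)/C=C/C[C@H](C)CC2(OCCO2)CC#C[C@@H](O)[C@@H]1C(C)C
F4 | step 18 | (3Z)-4-iodo allylic alcohol of the same ring (C3=C4 with iodine on C4 cis to C2; 2-hydroxy; otherwise as F3) | CC[Si](CC)(CC)O[C@H]1C[C@](C)(O[Si](CC)(CC)CC)/C=C/C[C@H](C)CC2(OCCO2)C/C(I)=C/[C@@H](O)[C@@H]1C(C)C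
F5 | step 6 | methyl (3R)-5-hydroxy-3-methyloct-7-enoate (both C5 epimers) | COC(=O)C[C@H](C)CC(O)CC=C
F6 | step 6 | methyl (R)-3-methyl-5-oxooct-7-enoate | COC(=O)C[C@H](C)CC(=O)CC=C
F7 | step 6 | methyl (R)-3-methyl-4-[2-(prop-2-en-1-yl)-1,3-dioxolan-2-yl]butanoate | COC(=O)C[C@H](C)CC1(CC=C)OCCO1
F8 | step 6 | methyl (R)-3-methyl-4-[2-(2-oxoethyl)-1,3-dioxolan-2-yl]butanoate | COC(=O)C[C@H](C)CC1(CC=O)OCCO1
F9 | step 10 | (S)-3-methyl-4-[2-(prop-2-yn-1-yl)-1,3-dioxolan-2-yl]butan-1-ol | OCC[C@H](C)CC1(CC#C)OCCO1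
F10 | step 10 | 5-{[(R)-3-methyl-4-[2-(prop-2-yn-1-yl)-1,3-dioxolan-2-yl]butyl]sulfanyl}-1-phenyl-1H-tetrazole | c1ccccc1-n1nnnc1SCC[C@H](C)CC1(CC#C)OCCO1
F11 | step 10 | 5-{[(R)-3-methyl-4-[2-(prop-2-yn-1-yl)-1,3-dioxolan-2-yl]butyl]sulfonyl}-1-phenyl-1H-tetrazole | c1ccccc1-n1nnnc1S(=O)(=O)CC[C@H](C)CC1(CC#C)OCCO1
F12 | step 10 | (S)-2-{[(4-methoxybenzyl)oxy]methyl}-2-methyloxirane (from (R)-2-methylglycidol) | C1[C@](C)(O1)COCc1ccc(OC)cc1
F13 | step 10 | (S)-1-(1,3-dithian-2-yl)-3-[(4-methoxybenzyl)oxy]-2-methylpropan-2-ol | S1CCCSC1C[C@](C)(O)COCc1ccc(OC)cc1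
F14 | step 10 | triethylsilyl ether of F13 | S1CCCSC1C[C@](C)(O[Si](CC)(CC)CC)COCc1ccc(OC)cc1
F15 | step 10 | (S)-3-(1,3-dithian-2-yl)-2-methyl-2-(triethylsilyloxy)propan-1-ol | S1CCCSC1C[C@](C)(O[Si](CC)(CC)CC)CO
F16 | step 10 | (S)-3-(1,3-dithian-2-yl)-2-methyl-2-(triethylsilyloxy)propanal | S1CCCSC1C[C@](C)(O[Si](CC)(CC)CC)C=O
F17 | step 10 | 2-[(2S,3E,6S)-2,6-dimethyl-7-[2-(prop-2-yn-1-yl)-1,3-dioxolan-2-yl]-2-(triethylsilyloxy)hept-3-en-1-yl]-1,3-dithiane | S1CCCSC1C[C@](C)(O[Si](CC)(CC)CC)/C=C/C[C@H](C)CC1(CC#C)OCCO1
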